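**Retrosynthetic overview**
1. Feature: the 3-alkyl-4-hydroxybenzoate ring is the only junction of the 15-membered lactone (C1, C2, C7–C14, O14, C=O and three arene carbons). Its C–OH, the ortho carbon bearing C1 and the para carbon bearing the carboxyl form the pattern that a 1-methoxy-3-silyloxydiene and a propiolate deliver.
2. Last C–C disconnection: both aryl bonds (C1-bearing carbon to its neighbouring CH, and carboxyl-bearing carbon to its other neighbouring CH) come from an intramolecular [4+2]/–MeOH of a C1-linked silyloxydiene with the O14 propiolate. HF·pyridine follows.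
3. Diene arm: the C1–CH2 bond is made by alkylating the 4-methoxybut-3-en-2-one enolate with the C1 allylic bromide. C1 itself comes from Pd methoxycarbonylation of the C2 enol triflate.
4. Chain: C10/C11 and C14 are set by two reagent-controlled Shi epoxidations separated by a cross-metathesis (vinyl to isopropylidene). Soft bromide opens at C10 with inversion, and TMSBr opens at C15 with the C14–O bond kept.
5. Ring order: the cyclohexene comes first, from 2-methylcyclohexane-1,3-dione (C7 by hydrazone alkylation, C6/C7 by CBS desymmetrisation, C6–Br by Appel inversion). The arene and the macrolactone then close together in one step.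

Key step: step 21

Numbering used throughout: C1 benzylic CH2, C2=C3 ring alkene, C6 ring CHBr, C7 quaternary, C8/C9 CH2, C10 CHBr, C11 carbinol, C12/C13 CH2, C14 ester CH, C15 CMe2Br. The target is 6S,7S,10R,11S,14S, with Br at C6 cis to the C7 methyl and trans to C8.
Assumption: hex-1-en-5-yne and the L-fructose-derived enantiomer of the Shi ketone (used only as a catalyst) are taken as purchasable.

**Step 1**
Reactants: 1 hex-1-en-5-yne; 2 oxirane
Product: 5 (3E)-4-methylocta-3,7-dien-1-ol, via (E)-dimethyl(2-methylhexa-1,5-dienyl)alane 3 (not isolated), via lithium butyl(dimethyl)(2-methylhexa-1,5-dienyl)alanate 4 (not isolated)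
Conditions: Me3Al, Cp2ZrCl2 (cat.), CH2Cl2, 0 °C → rt; n-BuLi, hexane–THF, −78 → 0 °C; 2, 0 °C → rt; aq. HCl
Reagents that add atoms: trimethylaluminium C[Al](C)C; n-butyllithium [Li]CCCC (atoms only in 4)
Why: Negishi zirconium-catalysed methylalumination adds Me and Al syn across the alkyne with Me on the internal carbon and should leave the isolated vinyl group alone, and the derived alanate opens oxirane with retention at the alkenyl carbon, so the E-C10=C11 alkene is fixed here.

**Step 2**
Reactants: 5 (3E)-4-methylocta-3,7-dien-1-ol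
Product: 6 (5E)-8-iodo-5-methylocta-1,5-diene
Conditions: I2, PPh3, imidazole, CH2Cl2, 0 °C
Reagents that add atoms: iodine II
Why: Appel-type iodination of an unhindered primary alcohol proceeds by SN2 on the alkoxyphosphonium salt and does not affect either alkene.

**Step 3**
Reactants: 7 2-methylcyclohexane-1,3-dione
Product: 8 3-(2,2-dimethylhydrazinyl)-2-methylcyclohex-2-en-1-one (mono-dimethylhydrazone of 7, vinylogous hydrazide tautomer)
Conditions: Me2NNH2, p-TsOH (cat.), toluene, reflux (−H2O)
Reagents that add atoms: N,N-dimethylhydrazine CN(C)N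
Why: Condensation of the cyclic 1,3-diketone with one equivalent of the hydrazine stops at the vinylogous hydrazide, the known device for turning the O-alkylation-prone dione into a C-nucleophile.

**Step 4**
Reactants: 8 ketodimethylhydrazone; 6 (5E)-8-iodo-5-methylocta-1,5-diene
Product: 11 2-methyl-2-[(3E)-4-methylocta-3,7-dien-1-yl]cyclohexane-1,3-dione, via potassium salt of the ketohydrazone 9 (not isolated), via racemic C-alkylated ketohydrazone 10 (not isolated)
Conditions: KH, THF, 0 °C; 6, 0 °C → rt; then Cu(OAc)2, THF–H2O, rt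
Reagents that add atoms: water O; potassium hydride [H-].[K+] (K only in 9)
Why: Aza-enolate (ketodimethylhydrazone) alkylation is C-selective with unactivated primary iodides where the parent dione would O-alkylate, and Cu(II)-assisted hydrazone hydrolysis then returns the prochiral 2,2-disubstituted dione, so C7 is built but not yet stereogenic.

**Step 5**
Reactants: 11 2,2-disubstituted dione
Product: 12 (2R,3R)-3-hydroxy-2-methyl-2-[(3E)-4-methylocta-3,7-dien-1-yl]cyclohexan-1-one (6R,7R; OH cis to the chain)
Conditions: (S)-Me-CBS (20 mol %), catecholborane (1.2 equiv), toluene, −78 → −50 °C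
Reagents that add atoms: none
Why: This is a Corey–Bakshi–Shibata reduction used as a desymmetrising monoreduction of a 2,2-disubstituted 1,3-diketone, in which the (S)-catalyst gives the (R)-carbinol (quaternary C7 as the large group) and the substrate bias for hydride attack from the methyl-bearing face selects the carbonyl that places OH cis to the chain, so C6 and C7 are set together, while catecholborane at this temperature does not hydroborate the alkenes.

**Step 6**
Reactants: 12 hydroxy ketone
Product: 13 (2S,3S)-3-bromo-2-methyl-2-[(3E)-4-methylocta-3,7-dien-1-yl]cyclohexan-1-one (6S,7S; Br trans to the chain)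
Conditions: CBr4, PPh3, toluene, 0 → 60 °C
Reagents that add atoms: carbon tetrabromide BrC(Br)(Br)Br
Why: The Appel reaction goes with inversion, because in the conformer with the chain equatorial the C6 oxyphosphonium group is axial and bromide enters equatorially (6S), and the neighbouring C2 carbonyl disfavours ionisation since a 1,2-shift from C7 would place a cation next to C=O.

**Step 7**
Reactants: 13 bromo ketone
Product: 15 (2S,3S,6RS)-3-bromo-2,6-dimethyl-2-[(3E)-4-methylocta-3,7-dien-1-yl]cyclohexan-1-one, via lithium enolate 14 (not isolated)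
Conditions: LDA (1.05 equiv), THF, −78 °C; MeI, DMPU, −78 → −30 °C
Reagents that add atoms: iodomethane CI; lithium diisopropylamide CC(C)[N-]C(C)C.[Li+] (Li only in 14)
Why: In this kinetic enolate alkylation C3 is the only enolisable position (C7 is quaternary), the equatorial bromide has no antiperiplanar hydrogen for E2, and the C3 configuration is irrelevant because C3 becomes sp2 in the next step.

**Step 8**
Reactants: 15 methylated bromo ketone
Product: 17 (5S,6S)-5-bromo-2,6-dimethyl-6-[(3E)-4-methylocta-3,7-dien-1-yl]cyclohex-1-en-1-yl triflate, via potassium enolate 16 (not isolated)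
Conditions: KHMDS, THF, −78 → −20 °C; PhNTf2, −78 °C → rt
Reagents that add atoms: N-phenylbis(trifluoromethanesulfonimide) O=S(=O)(N(c1ccccc1)S(=O)(=O)C(F)(F)F)C(F)(F)F; KHMDS C[Si](C)(C)[N-][Si](C)(C)C.[K+] (K only in 16)
Why: Enol triflate formation from the only possible enolate gives the tetrasubstituted C2=C3 alkene regiospecifically, as is known for 2,2,6-trisubstituted cyclohexanones.

**Step 9**
Reactants: 17 enol triflate
Product: 18 (10S,11S)-10,11-epoxide of 17
Conditions: ent-Shi ketone (30 mol %), Oxone, K2CO3, Bu4NHSO4, MeCN–DMM/aq. borate–EDTA buffer (pH 10.5), 0 °C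
Reagents that add atoms: potassium peroxymonosulfate [K+].[O-]S(=O)(=O)OO
Why: In the Shi asymmetric epoxidation the chiral dioxirane reacts with the electron-rich trisubstituted E-alkene much faster than with the vinyl group or the electron-poor enol triflate, and the L-fructose-derived ketone (spiro transition state) delivers oxygen to the face that gives the (10S,11S)-epoxide under reagent control.

**Step 10**
Reactants: 18 epoxide
Product: 19 (10R,11S)-10-bromo-11-ol
Conditions: Li2NiBr4, THF, 0 °C → rt; pH 7 buffer
Reagents that add atoms: dilithium tetrabromonickelate [Li+].[Li+].[Ni+2].[Br-].[Br-].[Br-].[Br-]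
Why: SN2 opening of a trisubstituted epoxide by soft bromide with only weak lithium assistance takes place at the secondary carbon C10 with inversion (10R) and leaves the C11–O bond (11S) untouched, which gives the anti bromohydrin of the E-alkene.

**Step 11**
Reactants: 19 bromohydrin
Product: 20 C11 O-triethylsilyl ether of 19
Conditions: TESOTf, 2,6-lutidine, CH2Cl2, −78 → 0 °C
Reagents that add atoms: triethylsilyl triflate CC[Si](CC)(CC)OS(=O)(=O)C(F)(F)F
Why: Silyl triflate/lutidine silylation is strong enough for the hindered tertiary alcohol, the base is too weak to close the bromohydrin, and the ether blocks that closure in all later basic steps.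

**Step 12**
Reactants: 20 enol triflate TES ether
Product: 21 methyl C1 ester (C2-CO2Me enoate; vinyl terminus at C14)
Conditions: Pd(OAc)2 (10 mol %), dppf, CO (1 atm), MeOH, Et3N, DMF, 60 °C
Reagents that add atoms: carbon monoxide [C-]#[O+]; methanol CO
Why: Palladium-catalysed methoxycarbonylation of an enol triflate (oxidative addition, CO insertion, methanolysis) brings in C1, is placed after steps 9–11 so that no C10=C11 alkene remains for a 5-exo Heck cyclisation, and unactivated secondary bromides do not add to Pd(0)/phosphine.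

**Step 13**
Reactants: 21 enoate; 22 2-methylbut-2-ene
Product: 23 enoate with the C14=C15 isopropylidene terminus
Conditions: Hoveyda–Grubbs II (5 mol %), 22 (excess), CH2Cl2, 40 °C
Reagents that add atoms: none
Why: Olefin cross-metathesis of a terminal alkene with excess 2-methylbut-2-ene gives the isopropylidene terminus, while the tetrasubstituted enoate alkene is inert to the ruthenium carbene.

**Step 14**
Reactants: 23 enoate
Product: 24 (14S)-14,15-epoxy enoate
Conditions: ent-Shi ketone (30 mol %), Oxone, K2CO3, Bu4NHSO4, MeCN–DMM/aq. borate–EDTA buffer (pH 10.5), 0 °C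
Reagents that add atoms: potassium peroxymonosulfate [K+].[O-]S(=O)(=O)OO
Why: In this second Shi epoxidation with the same ketone, C14=C15 is the only electron-rich alkene left (the ring alkene is tetrasubstituted, hindered and conjugated with the ester), and reagent control gives the (14S)-epoxide.

**Step 15**
Reactants: 24 epoxy enoate
Product: 25 C1 allylic alcohol (14,15-epoxide kept)
Conditions: DIBAL-H, CH2Cl2, −78 → −40 °C; Rochelle salt
Reagents that add atoms: none
Why: DIBAL-H 1,2-reduction of the conjugated ester to the allylic alcohol runs at a temperature at which the trisubstituted epoxide, the silyl ether and the secondary bromides are not reduced.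

**Step 16**
Reactants: 25 allylic alcohol
Product: 27 C1 allylic bromide (14,15-epoxide kept), via C1 mesylate 26 (not isolated)
Conditions: MsCl, Et3N, CH2Cl2, −40 °C; LiBr, THF, −40 → 0 °C; short filtration
Reagents that add atoms: lithium bromide [Li+].[Br-]; methanesulfonyl chloride CS(=O)(=O)Cl (atoms only in 26)
Why: Mesylation followed by bromide displacement under buffered, non-acidic conditions is the standard conversion of epoxide-bearing allylic alcohols into allylic bromides, and the hindered secondary bromides should not exchange with LiBr at 0 °C.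

**Step 17**
Reactants: 27 epoxy allylic bromide
Product: 28 C1 allylic bromide with C15–Br and C14 O-TMS
Conditions: TMSBr (1.1 equiv), CH2Cl2, −78 °C; volatiles removed, used crude
Reagents that add atoms: bromotrimethylsilane C[Si](C)(C)Br
Why: In the opening of an epoxide with a silyl bromide, O-silylation gives an oxonium ion whose cleavage has SN1 character, so bromide goes to the tertiary C15, the C14–O bond and its (S) configuration are kept, and O14 emerges already protected.

**Step 18**
Reactants: 28 allylic bromide; 29 (E)-4-methoxybut-3-en-2-one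
Product: 32 C14 alcohol carrying the C1-linked β-methoxyenone, via lithium dienolate 30 (not isolated), via C14 O-TMS enone 31 (not isolated)
Conditions: 29 (2.5 equiv), LDA, THF, −78 °C; 28, DMPU, −78 → −40 °C; then citric acid, MeOH, 0 °C
Reagents that add atoms: lithium diisopropylamide CC(C)[N-]C(C)C.[Li+] (Li only in 30)
Why: In this Stork–Danheiser-type kinetic α′-alkylation of a vinylogous ester the lithium dienolate reacts at its CH2 terminus with the primary allylic bromide by SN2 at a temperature at which E2 at the tertiary bromide should be slow, and the methanolic citric acid quench cleaves only the TMS ether.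

**Step 19**
Reactants: 32 C14 alcohol; 33 propiolic acid
Product: 34 C14 propiolate
Conditions: DCC, DMAP (cat.), CH2Cl2, −20 → 0 °C
Reagents that add atoms: none
Why: Steglich esterification at low temperature is the usual way to make propiolates, only the secondary OH is free, and catalytic DMAP is not basic enough to close the C14/C15 bromohydrin.

**Step 20**
Reactants: 34 propiolate enone
Product: 35 C14 propiolate carrying the C1-linked (1E,3Z)-1-methoxy-3-(tert-butyldimethylsilyloxy)diene (C11 O-TES)
Conditions: TBSOTf, i-Pr2NEt, Et2O, −78 → −20 °C; filtration through Et3N-washed silica, used at once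
Reagents that add atoms: tert-butyldimethylsilyl triflate CC(C)(C)[Si](C)(C)OS(=O)(=O)C(F)(F)F
Why: Soft enolisation with a silyl triflate and a hindered amine (the preparation of Danishefsky-type dienes) removes an α′-hydrogen next to C1 and gives the (3Z)-enol silane by minimising A(1,3) strain, and the non-nucleophilic base is chosen so that the propiolate is not attacked.

**Step 21**
Reactants: 35 silyloxydiene propiolate
Product: 37 aryl O-TBS, C11 O-TES bromophycolide A, via macrocyclic methoxycyclohexa-1,4-diene cycloadduct 36 (not isolated)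
Conditions: syringe-pump addition to toluene, BHT, 110 °C (0.5 mM final); then PPTS (cat.), CH2Cl2, rt
Reagents that add atoms: none
Why: Proposed new method: the nucleophilic diene terminus (the enol-silane CH that carries C1) bonds to the propiolate β-carbon and the methoxy-bearing terminus to the α-carbon in an asynchronous concerted [4+2], and cycloadduct 36 then loses methanol by PPTS-assisted ionisation of the doubly allylic, silyloxy-stabilised C–OMe and loss of the ring hydrogen at the C1-bearing carbon (OMe and C1 are cis, so a syn 1,4-elimination is not open) to give the aryl silyl ether. The closest known reactions are the intermolecular Diels–Alder benzannulation of 1-alkoxy-3-silyloxydienes with alkynoates to 4-hydroxybenzoates and arene-forming cycloadditions that close cyclophanes, but a 12-atom tether between these two partners has not been tried. The benzene ring closes by the cycloaddition itself (four diene carbons plus two alkyne carbons), and the 15-membered lactone closes in the same event in the bridged (meta-cyclophane) mode of a type-1 intramolecular Diels–Alder reaction, through the new bond between the C1-bearing carbon and the alkyne CH. No lasting stereocentre is formed, since the two sp3 ring carbons of 36 are erased on aromatisation and C6, C7, C10, C11 and C14 are not touched. The step needs regioselectivity (oxygen para and C1 meta to the carboxyl), secured by the polarity match of the 1,3-dioxygenated diene with the ynoate and not opposed by the long tether; it also needs an s-cis-capable diene, secured by the (1E,3Z) geometry that puts C1 and OMe outside, and ring closure over oligomerisation, secured by slow addition at high dilution. Neutral toluene leaves little path for ionisation of the β-acyloxy tertiary bromide or for E2 at the two hindered secondary bromides.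

**Step 22**
Reactants: 37 bis-silyl ether
Product: 38 bromophycolide A
Conditions: HF·pyridine, pyridine, THF, 0 °C → rt
Reagents that add atoms: none
Why: Acidic fluoride desilylation cleaves the aryl TBS and the tertiary TES ether, and avoiding basic fluoride keeps both bromohydrin-type units (C10/C11 and C14/C15) and the lactone intact.

**Compound list**
1 | hex-1-en-5-yne | C=CCCC#C | starting material
2 | oxirane | C1CO1 | starting material
3 | (E)-dimethyl(2-methylhexa-1,5-dienyl)alane | C[Al](C)/C=C(C)/CCC=C | intermediate
4 | lithium butyl(dimethyl)[(E)-2-methylhexa-1,5-dienyl]alanate | [Li+].CCCC[Al-](C)(C)/C=C(C)/CCC=C | intermediate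
5 | (3E)-4-methylocta-3,7-dien-1-ol | OCC/C=C(C)/CCC=C | intermediate
6 | (5E)-8-iodo-5-methylocta-1,5-diene | ICC/C=C(C)/CCC=C | intermediate
7 | 2-methylcyclohexane-1,3-dione | CC1C(=O)CCCC1=O | starting material
8 | 3-(2,2-dimethylhydrazinyl)-2-methylcyclohex-2-en-1-one | CN(C)NC1=C(C)C(=O)CCC1 | intermediate
9 | potassium salt of 8 | [K+].CN(C)N=C1CCCC([O-])=C1C | intermediate
10 | 3-(dimethylhydrazono)-2-methyl-2-[(3E)-4-methylocta-3,7-dienyl]cyclohexan-1-one (racemic) | CN(C)N=C1CCCC(=O)C1(C)CC/C=C(C)/CCC=C | intermediate
11 | 2-methyl-2-[(3E)-4-methylocta-3,7-dienyl]cyclohexane-1,3-dione | O=C1CCCC(=O)C1(C)CC/C=C(C)/CCC=C | intermediate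
12 | (2R,3R)-3-hydroxy-2-methyl-2-[(3E)-4-methylocta-3,7-dienyl]cyclohexan-1-one | C=CCC/C(C)=C/CC[C@]1(C)[C@H](O)CCCC1=O | intermediate
13 | (2S,3S)-3-bromo-2-methyl-2-[(3E)-4-methylocta-3,7-dienyl]cyclohexan-1-one | C=CCC/C(C)=C/CC[C@]1(C)[C@@H](Br)CCCC1=O | intermediate
14 | lithium enolate of 13 | [Li+].C=CCC/C(C)=C/CC[C@]1(C)[C@@H](Br)CCC=C1[O-] | intermediate
15 | (2S,3S)-3-bromo-2,6-dimethyl-2-[(3E)-4-methylocta-3,7-dienyl]cyclohexan-1-one (C3 epimers) | C=CCC/C(C)=C/CC[C@]1(C)[C@@H](Br)CCC(C)C1=O | intermediate
16 | potassium enolate of 15 | [K+].C=CCC/C(C)=C/CC[C@]1(C)[C@@H](Br)CCC(C)=C1[O-] | intermediate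
17 | C2 enol triflate (6S,7S) | C=CCC/C(C)=C/CC[C@]1(C)[C@@H](Br)CCC(C)=C1OS(=O)(=O)C(F)(F)F | intermediate
18 | (10S,11S)-10,11-epoxy enol triflate | C=CCC[C@]1(C)O[C@H]1CC[C@]2(C)[C@@H](Br)CCC(C)=C2OS(=O)(=O)C(F)(F)F | intermediate
19 | (10R,11S)-10-bromo-11-hydroxy enol triflate | C=CCC[C@](C)(O)[C@H](Br)CC[C@]1(C)[C@@H](Br)CCC(C)=C1OS(=O)(=O)C(F)(F)F | intermediate
20 | C11 O-TES enol triflate | C=CCC[C@](C)(O[Si](CC)(CC)CC)[C@H](Br)CC[C@]1(C)[C@@H](Br)CCC(C)=C1OS(=O)(=O)C(F)(F)F | intermediate
21 | methyl C1 enoate, vinyl terminus | C=CCC[C@](C)(O[Si](CC)(CC)CC)[C@H](Br)CC[C@]1(C)[C@@H](Br)CCC(C)=C1C(=O)OC | intermediate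
22 | 2-methylbut-2-ene | CC=C(C)C | starting material
23 | methyl C1 enoate, C14=C15 isopropylidene terminus | CC(C)=CCC[C@](C)(O[Si](CC)(CC)CC)[C@H](Br)CC[C@]1(C)[C@@H](Br)CCC(C)=C1C(=O)OC | intermediate
24 | (14S)-14,15-epoxy enoate | CC1(C)O[C@H]1CC[C@](C)(O[Si](CC)(CC)CC)[C@H](Br)CC[C@]2(C)[C@@H](Br)CCC(C)=C2C(=O)OC | intermediate
25 | epoxy C1 allylic alcohol | CC1(C)O[C@H]1CC[C@](C)(O[Si](CC)(CC)CC)[C@H](Br)CC[C@]2(C)[C@@H](Br)CCC(C)=C2CO | intermediate
26 | epoxy C1 allylic mesylate | CC1(C)O[C@H]1CC[C@](C)(O[Si](CC)(CC)CC)[C@H](Br)CC[C@]2(C)[C@@H](Br)CCC(C)=C2COS(C)(=O)=O | intermediate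
27 | epoxy C1 allylic bromide | CC1(C)O[C@H]1CC[C@](C)(O[Si](CC)(CC)CC)[C@H](Br)CC[C@]2(C)[C@@H](Br)CCC(C)=C2CBr | intermediate
28 | C1 allylic bromide, C15–Br, C14 O-TMS, C11 O-TES | C[Si](C)(C)O[C@H](C(C)(C)Br)CC[C@](C)(O[Si](CC)(CC)CC)[C@H](Br)CC[C@]1(C)[C@@H](Br)CCC(C)=C1CBr | intermediate
29 | (E)-4-methoxybut-3-en-2-one | CO/C=C/C(C)=O | starting material
30 | lithium dienolate of 29 | [Li+].C=C([O-])/C=C/OC | intermediate
31 | C14 O-TMS β-methoxyenone | C[Si](C)(C)O[C@H](C(C)(C)Br)CC[C@](C)(O[Si](CC)(CC)CC)[C@H](Br)CC[C@]1(C)[C@@H](Br)CCC(C)=C1CCC(=O)/C=C/OC | intermediate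
32 | C14 hydroxy β-methoxyenone | O[C@H](C(C)(C)Br)CC[C@](C)(O[Si](CC)(CC)CC)[C@H](Br)CC[C@]1(C)[C@@H](Br)CCC(C)=C1CCC(=O)/C=C/OC | intermediate
33 | propiolic acid | C#CC(=O)O | starting material
34 | C14 propiolate β-methoxyenone | C#CC(=O)O[C@H](C(C)(C)Br)CC[C@](C)(O[Si](CC)(CC)CC)[C@H](Br)CC[C@]1(C)[C@@H](Br)CCC(C)=C1CCC(=O)/C=C/OC | intermediate
35 | C14 propiolate with C1-linked (1E,3Z)-1-methoxy-3-TBSO-diene | C#CC(=O)O[C@H](C(C)(C)Br)CC[C@](C)(O[Si](CC)(CC)CC)[C@H](Br)CC[C@]1(C)[C@@H](Br)CCC(C)=C1C/C=C(O[Si](C)(C)C(C)(C)C)/C=C/OC | intermediate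
36 | macrocyclic methoxycyclohexa-1,4-diene cycloadduct (OMe and C1 cis, both faces; the two transient centres are left open) | CC1=C2CC3C=C(C(OC)C=C3O[Si](C)(C)C(C)(C)C)C(=O)O[C@H](C(C)(C)Br)CC[C@](C)(O[Si](CC)(CC)CC)[C@H](Br)CC[C@]2(C)[C@@H](Br)CC1 | intermediate
37 | aryl O-TBS, C11 O-TES bromophycolide A | CC1=C2Cc3cc(ccc3O[Si](C)(C)C(C)(C)C)C(=O)O[C@H](C(C)(C)Br)CC[C@](C)(O[Si](CC)(CC)CC)[C@H](Br)CC[C@]2(C)[C@@H](Br)CC1 | intermediate
38 | bromophycolide A | CC1=C2Cc3cc(ccc3O)C(=O)O[C@H](C(C)(C)Br)CC[C@](C)(O)[C@H](Br)CC[C@]2(C)[C@@H](Br)CC1 | target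

**Step count**
Total step count: 22. Longest linear sequence: 21 (steps 1, 2 and 4–22).

**Steps most likely to fail**

1. Step 21 (the labelled step). The effective molarity of the 12-atom tether may be so low that, at the dilution needed, ring closure is outrun by intermolecular cycloaddition, by protodesilylation of the diene by the methanol set free, or by thermal loss of HBr at C15.
Fallback: benzannulation and ring closure are separated, using known chemistry only. It sets out from 31, which is isolated by quenching step 18 with pH 7 buffer. TBSOTf/i-Pr2NEt gives the C14 O-TMS silyloxydiene F1. F1 is heated with excess allyl propiolate (C#CC(=O)OCC=C) in concentrated toluene solution, the known intermolecular benzannulation, and aromatised with PPTS to the allyl 3-alkyl-4-silyloxybenzoate F2. Citric acid/MeOH frees O14 to give the hydroxy allyl ester F3. Pd(PPh3)4/PhSiH3 removes the allyl group to give the seco acid F4. Shiina macrolactonisation (MNBA, DMAP, slow addition) then closes the lactone and returns to 37.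

2. Step 6. Substitution at the neopentyl C6 may lose to E2 toward C5 from the axial oxyphosphonium salt, or to ionisation with skeletal shift.
Fallback: activation and displacement are separated. It sets out from 12. ClCH2SO2Cl/pyridine gives the isolable, small and highly nucleofugal C6 chloromethanesulfonate F5. F5 is displaced in a second operation by naked bromide (LiBr, DMPU–toluene, 50 °C) with inversion, and the route is rejoined at 13.

3. Step 18. SN2 at the hindered allylic carbon may be slow enough for the dienolate to self-condense or to act as a base on the tertiary bromide.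
Fallback: the vinylogous ester is built stepwise on the substrate, and the tertiary bromide is introduced only after all basic steps. It sets out from 27. The lithium enolate of N-methoxy-N-methylacetamide gives the epoxy Weinreb amide F6. Ethynylmagnesium bromide converts F6 into the epoxy ynone F7. MeOH with catalytic DABCO (oxa-Michael addition) gives the epoxy β-methoxyenone F8. TMSBr (1.05 equiv, −78 °C) opens the epoxide and returns to 31, which is then desilylated to 32 as in step 18.

**Further compounds**
F1 | step 21 | C14 O-TMS, C11 O-TES (1E,3Z)-silyloxydiene | C[Si](C)(C)O[C@H](C(C)(C)Br)CC[C@](C)(O[Si](CC)(CC)CC)[C@H](Br)CC[C@]1(C)[C@@H](Br)CCC(C)=C1C/C=C(O[Si](C)(C)C(C)(C)C)/C=C/OC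
F2 | step 21 | allyl 3-alkyl-4-(TBSO)benzoate, C14 O-TMS | C[Si](C)(C)O[C@H](C(C)(C)Br)CC[C@](C)(O[Si](CC)(CC)CC)[C@H](Br)CC[C@]1(C)[C@@H](Br)CCC(C)=C1Cc2cc(C(=O)OCC=C)ccc2O[Si](C)(C)C(C)(C)C
F3 | step 21 | allyl 3-alkyl-4-(TBSO)benzoate, C14 OH | O[C@H](C(C)(C)Br)CC[C@](C)(O[Si](CC)(CC)CC)[C@H](Br)CC[C@]1(C)[C@@H](Br)CCC(C)=C1Cc2cc(C(=O)OCC=C)ccc2O[Si](C)(C)C(C)(C)C
F4 | step 21 | seco acid (C14 OH, aryl O-TBS, C11 O-TES) | O[C@H](C(C)(C)Br)CC[C@](C)(O[Si](CC)(CC)CC)[C@H](Br)CC[C@]1(C)[C@@H](Br)CCC(C)=C1Cc2cc(C(=O)O)ccc2O[Si](C)(C)C(C)(C)C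
F5 | step 6 | C6 chloromethanesulfonate of 12 | C=CCC/C(C)=C/CC[C@]1(C)[C@H](OS(=O)(=O)CCl)CCCC1=O
F6 | step 18 | epoxy Weinreb amide | CC1(C)O[C@H]1CC[C@](C)(O[Si](CC)(CC)CC)[C@H](Br)CC[C@]2(C)[C@@H](Br)CCC(C)=C2CCC(=O)N(C)OC
F7 | step 18 | epoxy ynone | CC1(C)O[C@H]1CC[C@](C)(O[Si](CC)(CC)CC)[C@H](Br)CC[C@]2(C)[C@@H](Br)CCC(C)=C2CCC(=O)C#C
F8 | step 18 | epoxy β-methoxyenone | CC1(C)O[C@H]1CC[C@](C)(O[Si](CC)(CC)CC)[C@H](Br)CC[C@]2(C)[C@@H](Br)CCC(C)=C2CCC(=O)/C=C/OC
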